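**Retrosynthetic overview**

- Guidongnin C is traced back to a 15-oxo-16-methylene precursor (C17 by α-methylenation, C16–H by hydrogenation). Ring D is closed by an intramolecular Mukaiyama–Michael addition of an 8-acetyl group onto a ring C enone (C13–C16), which leaves C11 as a silyl enol ether.
- Ring C comes from a Diels–Alder reaction of butadiene with the 8-acetyl-Δ8(9) δ-lactone (C9–C11, C8–C14). Ring B (δ-lactone C7–O–C20) and the C19–O–C6 γ-lactone form together when a C19/O20 cage acetal is opened, reduced and relactonised.
- The strategy rests on ring A (C1–C5, C10): a cis-fused γ-lactone (C19–O–C6) sits on quaternary C4 and on C5, beside C10, which in the 6,7-seco skeleton carries two one-carbon arms (C20 and C9). This unit is the adduct of a spiro-dioxane diene and 5-menthyloxy-4-methylbutenolide (bonds C3–C4 and C5–C10).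
- Ring order: A with γ-lactone, then B, then C, then D.

Key step: step 3

Remark: atoms are numbered as in the ent-kaurane skeleton (ring A = C1–C5, C10; ring B = lactone C7–O–C20; ring C = C8, C9, C11–C14; ring D = C8, C13–C16), and the crystalline menthyl acetal is taken to be the (5R) epimer drawn for 6.

**Route**

Step 1
Reactants: 1 2,2-dimethyl-1,3-dioxan-5-one; 2 allyltriphenylphosphonium bromide
Product: 3 5-allylidene-2,2-dimethyl-1,3-dioxane
Conditions: n-BuLi, THF, −78 °C → rt
Reagents that add atoms: none
Why: Wittig olefination by the allyl ylide at its α-carbon should give the semicyclic diene, and the two identical CH2O arms of the ketone leave no alkene geometry to control.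

Step 2
Reactants: 4 5-hydroxy-4-methylfuran-2(5H)-one; 5 (−)-menthol
Product: 6 (5R)-5-(menthyloxy)-4-methylfuran-2(5H)-one
Conditions: TsOH (cat.), PhMe, reflux, Dean–Stark; crystallisation from hexane, mother liquor re-equilibrated with TsOH
Reagents that add atoms: none
Why: Acid-catalysed acetalisation of the lactol gives both acetal epimers, which interconvert under acid, so crystallisation should funnel the material into the (5R) epimer (crystallisation-induced diastereomer transformation) and set the acetal centre (later C19).

Step 3
Reactants: 3 5-allylidene-2,2-dimethyl-1,3-dioxane; 6 (5R)-5-(menthyloxy)-4-methylfuran-2(5H)-one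
Product: 7 Diels–Alder adduct (ring A cyclohexene spiro-fused to the dioxane at C10 and cis-fused to the 19-menthyloxy γ-lactone)
Conditions: ZnCl2 (1 equiv), BHT (cat.), CH2Cl2, 40 °C, sealed tube
Reagents that add atoms: none
Why: This is a concerted, asynchronous [4+2] cycloaddition of the type known for 5-alkoxy-2(5H)-furanones as chiral dienophiles, with ZnCl2 on the lactone carbonyl lowering the LUMO. The unsubstituted diene terminus C3 (largest HOMO coefficient) bonds to the methyl-bearing β-carbon C4 and the spiro-substituted terminus C10 to the α-carbon C5, so no bond joins two fully substituted carbons. Ring A closes in an intermolecular six-membered cycloaddition mode, and suprafacial addition to the butenolide makes the γ-lactone cis-fused. C4 and C5 are set by the menthyloxy group on C19, which shields one face of the butenolide so that the diene adds anti to it. Only diastereofacial selectivity is needed, because the symmetric dioxane terminus makes endo and exo approach equivalent and leaves C10 non-stereogenic until its arms are told apart.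

Step 4
Reactants: 7 Diels–Alder adduct
Product: 9 cage acetal alcohol, via diol 8 (not isolated)
Conditions: TsOH·H2O (0.2 equiv), THF–H2O, 50 °C; then PhMe, 80 °C, 4 Å MS
Reagents that add atoms: none
Why: Acetonide hydrolysis is followed by intramolecular transacetalisation, in which the C19 oxocarbenium ion formed on loss of menthol can be reached only by the CH2OH arm cis to it on ring A, so that arm becomes C20 inside the cage, the other stays free as C9, C10 is set by the C4/C5 centres and the C19 configuration is fixed by the cage.

Step 5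
Reactants: 9 cage acetal alcohol
Product: 10 cage acetal aldehyde
Conditions: Dess–Martin periodinane, CH2Cl2, rt
Reagents that add atoms: none
Why: Dess–Martin oxidation of the neopentyl primary alcohol should give the C9 aldehyde without touching the acyloxy acetal, and the quaternary α-carbon rules out epimerisation or alkene migration.

Step 6
Reactants: 10 cage acetal aldehyde; 11 ethyl (triphenylphosphoranylidene)acetate
Product: 12 cage acetal (E)-enoate
Conditions: PhMe, 90 °C
Reagents that add atoms: none
Why: Wittig olefination with the stabilised, non-basic ylide adds C8 and C7 to C9, and the alkene geometry is of no consequence because the bond is saturated in step 7.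

Step 7
Reactants: 12 cage acetal (E)-enoate
Product: 13 cage acetal saturated ester
Conditions: H2 (3 bar), 10% Pd/C, EtOAc, rt
Reagents that add atoms: none
Why: Heterogeneous catalytic hydrogenation should saturate both the enoate and the ring A C1=C2 bond in one operation, creating no stereocentre and leaving the acetal cage intact.

Step 8
Reactants: 13 cage acetal saturated ester
Product: 15 spiro bis-lactone, via dihydroxy diacid 14 (not isolated)
Conditions: NaOH, NaBH4, MeOH–H2O, 0 °C → rt; 2 M HCl; then TsOH (cat.), PhMe, reflux, Dean–Stark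
Reagents that add atoms: none
Why: Saponification of the acyloxy acetal frees the C19 aldehyde (as its lactol), which NaBH4 reduces, and acid-catalysed lactonisation then converges on the only arrangement in which both hydroxyls are acylated (C19–O–C6 γ-lactone plus C20–O–C7 δ-lactone), because the C19 hydroxyl cannot reach C7 and any C6–O–C20 lactone re-equilibrates.

Step 9
Reactants: 15 spiro bis-lactone
Product: 16 8-acetyl bis-lactone (C8 epimers)
Conditions: LiN(iPr)2 (1.1 equiv), THF, −78 °C; MeC(O)N(OMe)Me, −78 → 0 °C; aq. NH4Cl
Reagents that add atoms: N-methoxy-N-methylacetamide, CC(=O)N(C)OC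
Why: Claisen-type C-acylation of the δ-lactone lithium enolate by the N-methoxy-N-methyl amide (stable chelated adduct, no over-reaction) should occur at the C8 methylene and not at C5–H, which lies between two quaternary carbons; the C8 configuration is erased in step 10.

Step 10
Reactants: 16 8-acetyl bis-lactone
Product: 18 8-acetyl-8,9-dehydro bis-lactone, via selenide 17 (not isolated)
Conditions: PhSeCl, pyridine, CH2Cl2, 0 °C; then 30% H2O2, 0 °C; used crude
Reagents that add atoms: none
Why: α-Selenenylation of the β-keto lactone and selenoxide syn-elimination can only take a hydrogen from C9, so the endocyclic C8=C9 alkylidene β-keto lactone should form as a single isomer.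

Step 11
Reactants: 18 8-acetyl-8,9-dehydro bis-lactone; 19 buta-1,3-diene
Product: 20 ring C cyclohexene (8-acetyl, C12=C13, cis-fused to ring B)
Conditions: ZnCl2, CH2Cl2, −20 °C → rt, sealed tube
Reagents that add atoms: none
Why: Lewis-acid-promoted Diels–Alder reaction of the doubly activated alkene closes ring C with a cis B/C fusion (suprafacial addition), and the diene should approach the face of ring B anti to C5, whose lactone carbonyl lies gauche to C9, which sets C8 and C9 with C11 syn to C1.

Step 12
Reactants: 20 ring C cyclohexene
Product: 21 C11 allylic alcohol (C11 epimers)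
Conditions: SeO2 (0.3 equiv), t-BuOOH (3 equiv), CH2Cl2, rt → 40 °C
Reagents that add atoms: tert-butyl hydroperoxide, CC(C)(C)OO; selenium dioxide (catalytic oxygen carrier), O=[Se]=O
Why: SeO2 allylic oxidation (ene reaction then [2,3]-sigmatropic shift) places oxygen on the carbon that loses hydrogen, which should be C11 and not C14, because C14 is neopentyl and β to the two carbonyl groups on C8; the C11 configuration is irrelevant here.

Step 13
Reactants: 21 C11 allylic alcohol
Product: 22 C11 enone (C11=O, C12=C13)
Conditions: Dess–Martin periodinane, CH2Cl2, rt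
Reagents that add atoms: none
Why: Dess–Martin oxidation of the secondary allylic alcohol under neutral conditions should give the enone without epimerising C9.

Step 14
Reactants: 22 C11 enone
Product: 24 bicyclo[3.2.1]octane C11 silyl enol ether (15-ketone), via silyl enol ether 23 (not isolated)
Conditions: LiN(SiMe3)2, THF, −78 °C; TBSOTf (1.2 equiv); then Tf2NH (5 mol %), CH2Cl2, −78 → −20 °C
Reagents that add atoms: tert-butyldimethylsilyl triflate, CC(C)(C)[Si](C)(C)OS(=O)(=O)C(F)(F)F
Why: Kinetic enolisation and O-silylation of the methyl ketone followed by intramolecular Mukaiyama–Michael addition (5-exo-trig) to the enone β-carbon C13 closes ring D; the acetyl group on C8 reaches only its own face, which sets C13, and silyl transfer leaves C11 as an enol ether, so the C11 and C15 carbonyls stay differentiated.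

Step 15
Reactants: 24 bicyclo[3.2.1]octane C11 silyl enol ether
Product: 25 11-silyloxy 15-ketone
Conditions: H2 (20 bar), 10% Pd/C, EtOAc, rt
Reagents that add atoms: none
Why: Heterogeneous hydrogenation of the enol ether leaves ketone and lactones untouched, and hydrogen should add to the face carrying the two-carbon bridge, away from the quaternary C10 on C9, so the silyloxy group at C11 ends up cis to C10 (equatorial on ring C).

Step 16
Reactants: 25 11-silyloxy 15-ketone
Product: 28 16-methylene 15-ketone, via Mannich base 26 (not isolated), via methiodide 27 (not isolated)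
Conditions: LiN(SiMe3)2, THF, −78 °C; CH2=NMe2+ I−, −78 → 0 °C; MeI, CH2Cl2, rt; aq. NaHCO3
Reagents that add atoms: dimethylmethyleneammonium iodide, C=[N+](C)C.[I-]
Why: Mannich α-methylenation works here because C16 is the only enolisable position of the C15 ketone (C8 is quaternary), and quaternisation followed by E1cB elimination gives the exocyclic enone with no new stereocentre.

Step 17
Reactants: 28 16-methylene 15-ketone
Product: 29 11-O-TBS guidongnin C
Conditions: H2 (1 atm), 10% Pd/C, EtOAc, 0 °C
Reagents that add atoms: none
Why: Catalytic hydrogenation should deliver hydrogen to the exo face of the exocyclic alkene (the side of the one-carbon bridge C14), which sets C16 with the methyl group pointing toward C12 under kinetic control, and no base is used afterwards that could epimerise it.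

Step 18
Reactants: 29 11-O-TBS guidongnin C
Product: 30 guidongnin C
Conditions: HF·pyridine, THF, 0 °C → rt
Reagents that add atoms: none
Why: Fluoride-mediated desilylation under weakly acidic conditions frees the C11 hydroxyl without risk to the lactones or the epimerisable C16 centre.

**Compound list**

1 | 2,2-dimethyl-1,3-dioxan-5-one | CC1(C)OCC(=O)CO1 | starting material
2 | allyltriphenylphosphonium bromide | C=CC[P+](c1ccccc1)(c1ccccc1)c1ccccc1.[Br-] | starting material
3 | 5-allylidene-2,2-dimethyl-1,3-dioxane | C=CC=C1COC(C)(C)OC1 | intermediate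
4 | 5-hydroxy-4-methylfuran-2(5H)-one | CC1=CC(=O)OC1O | starting material
5 | (−)-menthol | CC(C)[C@@H]1CC[C@@H](C)C[C@H]1O | starting material
6 | (5R)-5-(menthyloxy)-4-methylfuran-2(5H)-one | CC1=CC(=O)O[C@H]1O[C@@H]1C[C@H](C)CC[C@H]1C(C)C | intermediate
7 | Diels–Alder adduct: ring A cyclohexene (C1=C2), C10 spiro to the 2,2-dimethyl-1,3-dioxane, γ-lactone cis-fused at C4–C5, C4 methyl, C19 menthyloxy acetal anti to the ring A bonds | C[C@@]12CC=CC3(COC(C)(C)OC3)[C@@H]1C(=O)O[C@H]2O[C@@H]1C[C@H](C)CC[C@H]1C(C)C | intermediate
8 | diol of 7 (two CH2OH on C10, menthyl acetal kept) | C[C@@]12CC=CC(CO)(CO)[C@@H]1C(=O)O[C@H]2O[C@@H]1C[C@H](C)CC[C@H]1C(C)C | intermediate (not isolated)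
9 | cage acetal alcohol: C19 acetal CH bonded to the lactone oxygen and to O20 (C20 on C10, cis to C19), free C9 hydroxymethyl on the other face of C10, C1=C2 | O=C1O[C@@H]2OC[C@@]3(CO)C=CC[C@]2(C)[C@@H]13 | intermediate
10 | cage acetal aldehyde (C9 = CHO) | O=C1O[C@@H]2OC[C@@]3(C=O)C=CC[C@]2(C)[C@@H]13 | intermediate
11 | ethyl (triphenylphosphoranylidene)acetate | CCOC(=O)C=P(c1ccccc1)(c1ccccc1)c1ccccc1 | starting material
12 | cage acetal (E)-enoate (C9=C8–C7O2Et) | O=C1O[C@@H]2OC[C@@]3(/C=C/C(=O)OCC)C=CC[C@]2(C)[C@@H]13 | intermediate
13 | cage acetal saturated ester (ring A saturated, C9H2–C8H2–C7O2Et) | O=C1O[C@@H]2OC[C@@]3(CCC(=O)OCC)CCC[C@]2(C)[C@@H]13 | intermediate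
14 | dihydroxy diacid (C19 and C20 CH2OH, C6 and C7 CO2H) | OC(=O)CC[C@]1(CO)CCC[C@@](C)(CO)[C@H]1C(=O)O | intermediate (not isolated)
15 | spiro bis-lactone: γ-lactone C19–O–C6 on ring A, δ-lactone C20–O–C7 spiro at C10 | O=C1CC[C@@]2(CCC[C@@]3(C)COC(=O)[C@H]32)CO1 | intermediate
16 | 8-acetyl bis-lactone (C8 epimers) | CC(=O)C1C[C@@]2(CCC[C@@]3(C)COC(=O)[C@H]32)COC1=O | intermediate
17 | 8-acetyl-8-phenylselanyl bis-lactone | CC(=O)C1([Se]c2ccccc2)C[C@@]2(CCC[C@@]3(C)COC(=O)[C@H]32)COC1=O | intermediate (not isolated)
18 | 8-acetyl-8,9-dehydro bis-lactone (C8=C9 in ring B) | CC(=O)C1=C[C@@]2(CCC[C@@]3(C)COC(=O)[C@H]32)COC1=O | intermediate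
19 | buta-1,3-diene | C=CC=C | starting material
20 | ring C cyclohexene: cis-fused to ring B, C8 acetyl, C12=C13 | CC(=O)[C@]12CC=CC[C@H]1[C@@]1(CCC[C@@]3(C)COC(=O)[C@H]31)COC2=O | intermediate
21 | C11 allylic alcohol (C11 epimers) | CC(=O)[C@]12CC=CC(O)[C@H]1[C@@]1(CCC[C@@]3(C)COC(=O)[C@H]31)COC2=O | intermediate
22 | C11 enone | CC(=O)[C@]12CC=CC(=O)[C@H]1[C@@]1(CCC[C@@]3(C)COC(=O)[C@H]31)COC2=O | intermediate
23 | C15 tert-butyldimethylsilyl enol ether of 22 | C=C(O[Si](C)(C)C(C)(C)C)[C@]12CC=CC(=O)[C@H]1[C@@]1(CCC[C@@]3(C)COC(=O)[C@H]31)COC2=O | intermediate (not isolated)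
24 | bicyclo[3.2.1]octane (ring D closed, C15 ketone) with C11=C12 silyl enol ether | C1C(=O)[C@]23C[C@H]1C=C(O[Si](C)(C)C(C)(C)C)[C@H]2[C@@]1(CCC[C@@]2(C)COC(=O)[C@H]21)COC3=O | intermediate
25 | 11-silyloxy 15-ketone (OTBS cis to C10) | C1C(=O)[C@]23C[C@H]1C[C@@H](O[Si](C)(C)C(C)(C)C)[C@H]2[C@@]1(CCC[C@@]2(C)COC(=O)[C@H]21)COC3=O | intermediate
26 | C16 dimethylaminomethyl ketone (Mannich base) | CN(C)CC1C(=O)[C@]23C[C@H]1C[C@@H](O[Si](C)(C)C(C)(C)C)[C@H]2[C@@]1(CCC[C@@]2(C)COC(=O)[C@H]21)COC3=O | intermediate (not isolated)
27 | methiodide of 26 | C[N+](C)(C)CC1C(=O)[C@]23C[C@H]1C[C@@H](O[Si](C)(C)C(C)(C)C)[C@H]2[C@@]1(CCC[C@@]2(C)COC(=O)[C@H]21)COC3=O.[I-] | intermediate (not isolated)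
28 | 16-methylene 15-ketone (11-OTBS) | C=C1C(=O)[C@]23C[C@H]1C[C@@H](O[Si](C)(C)C(C)(C)C)[C@H]2[C@@]1(CCC[C@@]2(C)COC(=O)[C@H]21)COC3=O | intermediate
29 | 11-O-TBS guidongnin C | C[C@H]1C(=O)[C@]23C[C@H]1C[C@@H](O[Si](C)(C)C(C)(C)C)[C@H]2[C@@]1(CCC[C@@]2(C)COC(=O)[C@H]21)COC3=O | intermediate
30 | guidongnin C | C[C@H]1C(=O)[C@]23C[C@H]1C[C@@H](O)[C@H]2[C@@]1(CCC[C@@]2(C)COC(=O)[C@H]21)COC3=O | target

**Step count**

Total: 18 steps. Longest linear sequence: 17 steps (step 1 or step 2, then steps 3–18).

**Steps most likely to fail**

Step 3. The cycloaddition may stall: the β-methyl butenolide is a weak dienophile and the diene must reach an s-cis conformation against its ring CH2 group, so diene polymerisation or Lewis-acid loss of the acetonide could outrun bond formation. The fallback sets out from diene 3 and uses the more electron-poor citraconic anhydride (PhMe, 80 °C), which should give the racemic cis-anhydride adduct F1 with the same regiochemistry. Reduction with LiAlH(OtBu)3 at −78 °C, which attacks the carbonyl next to the quaternary carbon, would give the hydroxy lactone F2. Acid-catalysed acetalisation of F2 with menthol 5 and separation of the diastereomeric acetals by crystallisation comes back to the route at 7, at the cost of half the material.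

Step 12. Hydrogen abstraction may occur at C14 instead of C11, or SeO2 may oxidise the acetyl methyl group. The fallback sets out from 18 and avoids allylic oxidation: a thiazolium-catalysed Stetter reaction with 4-chlorobutanal (Et3N, dioxane, 70 °C) should add the acyl carbon C11 to C9 from the face anti to C5 and give the Stetter adduct F3. Treatment with K2CO3 and NaI in acetone would close ring C by axial alkylation of the β-keto lactone enolate (cis fusion) to the ring C diketone F4. IBX in DMSO at 70 °C can dehydrogenate only across C12–C13 and comes back to the route at 22.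

Step 15. The hindered enol ether may not take up hydrogen, or hydrogen may be delivered from the face of C10 and give the C11 epimer. The fallback sets out from 22 and fixes C11 before ring D exists: Luche reduction (NaBH4, CeCl3·7H2O, MeOH, −78 °C) with hydride attack on the convex face should give the allylic alcohol F5, and TBSOTf with 2,6-lutidine the silyl ether F6. Enolisation of the methyl ketone with LiN(SiMe3)2 and iodination with N-iodosuccinimide would give the iodomethyl ketone F7. A 5-exo-trig radical cyclisation (Bu3SnH, AIBN, PhH, 80 °C, slow addition) then forms C16–C13 and comes back to the route at 25.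

**Further compounds**

F1 | step 3 | racemic cis-anhydride adduct of 3 and citraconic anhydride (one enantiomer drawn) | C[C@@]12CC=CC3(COC(C)(C)OC3)[C@@H]1C(=O)OC2=O
F2 | step 3 | racemic hydroxy lactone (C19 lactol, anomer mixture; one enantiomer drawn) | C[C@@]12CC=CC3(COC(C)(C)OC3)[C@@H]1C(=O)OC2O
F3 | step 12 | Stetter adduct (C9 4-chlorobutanoyl, C8 epimers) | CC(=O)C1[C@@H](C(=O)CCCCl)[C@@]2(CCC[C@@]3(C)COC(=O)[C@H]32)COC1=O
F4 | step 12 | ring C diketone (saturated ring C, C11 ketone, C8 acetyl) | CC(=O)[C@]12CCCC(=O)[C@H]1[C@@]1(CCC[C@@]3(C)COC(=O)[C@H]31)COC2=O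
F5 | step 15 | C11 allylic alcohol with OH cis to C10 | CC(=O)[C@]12CC=C[C@@H](O)[C@H]1[C@@]1(CCC[C@@]3(C)COC(=O)[C@H]31)COC2=O
F6 | step 15 | tert-butyldimethylsilyl ether of F5 | CC(=O)[C@]12CC=C[C@@H](O[Si](C)(C)C(C)(C)C)[C@H]1[C@@]1(CCC[C@@]3(C)COC(=O)[C@H]31)COC2=O
F7 | step 15 | iodomethyl ketone | ICC(=O)[C@]12CC=C[C@@H](O[Si](C)(C)C(C)(C)C)[C@H]1[C@@]1(CCC[C@@]3(C)COC(=O)[C@H]31)COC2=O
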